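**Retrosynthetic overview**
- The two ring A phenols are unmasked last, by hydrogenolysis of a bis(benzyl) ether of the depside.
- Key disconnection: the depside C(aryl)–O bond between the carboxylate oxygen of ring A and C4 of ring B, formed by copper-mediated oxidative coupling of 2,4-bis(benzyloxy)-6-propylbenzoic acid with the ring B C4 boronic acid.
- The feature the plan rests on: in ring B (C1 CO2Me, C2 OMe, C6 propyl) C4 is the only ring carbon whose two neighbours (C3 and C5) both carry hydrogen, so a sterically governed C–H borylation puts boron exactly where the ester oxygen must go. The ring A carbonyl carbon, flanked by the C2 oxygen and the C6 propyl group, is never attacked.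
- The ring B propyl chain comes from lateral lithiation and ethylation of methyl 2-methoxy-6-methylbenzoate; the ring A acid comes from methyl divarate by dibenzylation and saponification.
- No ring is formed in the route; both benzene rings are bought intact.

Key step: step 6

Remark: methyl divarate is taken as purchasable, and the pinacol boronate is hydrolysed to the free boronic acid before the coupling because pinacol esters transmetalate sluggishly to copper and released pinacol binds the metal.

**Step 1**
Reactants: 1 methyl 2-methoxy-6-methylbenzoate; 2 iodoethane
Product: 4 methyl 2-methoxy-6-propylbenzoate, via benzylic lithium species 3 (not isolated)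
Conditions: LiN(i-Pr)2 (LDA, 1.15 equiv), THF, −78 °C (ester added to base); then EtI, −78 → 0 °C; aq. NH4Cl
Reagents that add atoms: none
Why: Lateral lithiation of an ortho-toluate gives the ester-conjugated benzylic anion 3 at −78 °C, where the di-ortho-substituted ester resists self-condensation, and the anion should be C-alkylated by the primary iodide in an SN2 reaction.

**Step 2**
Reactants: 4 methyl 2-methoxy-6-propylbenzoate; 5 bis(pinacolato)diboron
Product: 6 methyl 2-methoxy-6-propyl-4-(4,4,5,5-tetramethyl-1,3,2-dioxaborolan-2-yl)benzoate
Conditions: [Ir(OMe)(cod)]2 (1.5 mol %), 4,4'-di-tert-butyl-2,2'-bipyridine (3 mol %), B2pin2 (1.0 equiv), THF, 80 °C, N2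
Reagents that add atoms: none
Why: Sterically governed iridium-catalysed aromatic C–H borylation, in which the trivalent iridium tris(boryl) bipyridine complex avoids C–H bonds next to a substituent, so of C3–H, C4–H and C5–H only C4–H, which has hydrogen on both sides, is expected to react.

**Step 3**
Reactants: 6 methyl 2-methoxy-6-propyl-4-(4,4,5,5-tetramethyl-1,3,2-dioxaborolan-2-yl)benzoate
Product: 7 [3-methoxy-4-(methoxycarbonyl)-5-propylphenyl]boronic acid
Conditions: NaIO4 (3 equiv), NH4OAc (3 equiv), acetone/H2O (1:1), rt
Reagents that add atoms: water, O
Why: Oxidative cleavage of a pinacol boronate, in which the hydrolysis equilibrium is pulled to the boronic acid as periodate cleaves the released pinacol to acetone (glycol cleavage) under buffered conditions that leave the methyl ester untouched.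

**Step 4**
Reactants: 8 methyl 2,4-dihydroxy-6-propylbenzoate (methyl divarate); 9 benzyl bromide
Product: 10 methyl 2,4-bis(benzyloxy)-6-propylbenzoate
Conditions: BnBr (2.5 equiv), K2CO3 (3 equiv), DMF, 60 °C
Reagents that add atoms: benzyl bromide (second equivalent, the same compound as 9), BrCc1ccccc1
Why: Twofold Williamson ether synthesis, in which each of the two phenoxides, including the hydrogen-bonded C2–OH, should be O-benzylated by one equivalent of the reactive benzylic bromide in warm DMF.

**Step 5**
Reactants: 10 methyl 2,4-bis(benzyloxy)-6-propylbenzoate
Product: 12 2,4-bis(benzyloxy)-6-propylbenzoic acid, via potassium carboxylate 11 (not isolated)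
Conditions: KOH (excess), DMSO/H2O (4:1), 90 °C; then 1 M HCl, 0 °C
Reagents that add atoms: potassium hydroxide, [K+].[OH-]
Why: Saponification (acyl–oxygen cleavage) of a di-ortho-substituted methyl benzoate, made feasible by poorly solvated hydroxide in hot aqueous DMSO, with benzyl ethers inert to base and cold acidification avoiding protodecarboxylation of the electron-rich acid.

**Step 6**
Reactants: 7 [3-methoxy-4-(methoxycarbonyl)-5-propylphenyl]boronic acid; 12 2,4-bis(benzyloxy)-6-propylbenzoic acid
Product: 13 3-methoxy-4-(methoxycarbonyl)-5-propylphenyl 2,4-bis(benzyloxy)-6-propylbenzoate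
Conditions: 7 (2 equiv), Cu(OTf)2 (40 mol %), urea (1 equiv), 4 Å MS, EtOAc, air, 60 °C
Reagents that add atoms: none
Why: Chan–Lam oxidative C(aryl)–O coupling, in which the aryl group of 7 passes from boron to divalent copper, the carboxylate of 12 binds the metal, oxidation gives a trivalent copper aryl carboxylate, reductive elimination forms the O–C4 bond, and air returns monovalent copper to the divalent state. The closest known reaction type is the Cu(OTf)2-mediated coupling of benzoic acids with arylboronic acids to phenolic esters. No ring is closed and no stereocentre is formed. The bond is made at the carboxylate oxygen, two atoms away from the carbonyl carbon shielded by the C2 benzyloxy and C6 propyl groups, so no tetrahedral intermediate at the crowded acyl centre is needed. Site selectivity on ring B is fixed by the position of boron, and chemoselectivity is secured because both ring A phenols are benzylated and the carboxylate is the only oxygen nucleophile, while the excess of 7 and the molecular sieves offset protodeboronation and phenol formation.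

**Step 7**
Reactants: 13 3-methoxy-4-(methoxycarbonyl)-5-propylphenyl 2,4-bis(benzyloxy)-6-propylbenzoate
Product: 14 3-methoxy-4-(methoxycarbonyl)-5-propylphenyl 2,4-dihydroxy-6-propylbenzoate (target)
Conditions: H2 (1 atm), 10% Pd/C, EtOAc, rt
Reagents that add atoms: none
Why: Heterogeneous catalytic hydrogenolysis of the two benzylic C–O bonds over zerovalent palladium, under neutral conditions in a non-nucleophilic solvent that should leave the aryl ester, the methyl ester and the methyl ether intact.

**Compound list**
1 | methyl 2-methoxy-6-methylbenzoate | COC(=O)c1c(C)cccc1OC | starting material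
2 | iodoethane | CCI | starting material
3 | [2-methoxy-6-(methoxycarbonyl)benzyl]lithium | [Li]Cc1cccc(OC)c1C(=O)OC | intermediate
4 | methyl 2-methoxy-6-propylbenzoate | CCCc1cccc(OC)c1C(=O)OC | intermediate
5 | bis(pinacolato)diboron | CC1(C)OB(OC1(C)C)B1OC(C)(C)C(C)(C)O1 | starting material
6 | methyl 2-methoxy-6-propyl-4-(4,4,5,5-tetramethyl-1,3,2-dioxaborolan-2-yl)benzoate | CCCc1cc(B2OC(C)(C)C(C)(C)O2)cc(OC)c1C(=O)OC | intermediate
7 | [3-methoxy-4-(methoxycarbonyl)-5-propylphenyl]boronic acid | CCCc1cc(B(O)O)cc(OC)c1C(=O)OC | intermediate
8 | methyl 2,4-dihydroxy-6-propylbenzoate (methyl divarate) | CCCc1cc(O)cc(O)c1C(=O)OC | starting material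
9 | benzyl bromide | BrCc1ccccc1 | starting material
10 | methyl 2,4-bis(benzyloxy)-6-propylbenzoate | CCCc1cc(OCc2ccccc2)cc(OCc2ccccc2)c1C(=O)OC | intermediate
11 | potassium 2,4-bis(benzyloxy)-6-propylbenzoate | CCCc1cc(OCc2ccccc2)cc(OCc2ccccc2)c1C(=O)[O-].[K+] | intermediate
12 | 2,4-bis(benzyloxy)-6-propylbenzoic acid | CCCc1cc(OCc2ccccc2)cc(OCc2ccccc2)c1C(=O)O | intermediate
13 | 3-methoxy-4-(methoxycarbonyl)-5-propylphenyl 2,4-bis(benzyloxy)-6-propylbenzoate | CCCc1cc(OCc2ccccc2)cc(OCc2ccccc2)c1C(=O)Oc1cc(CCC)c(C(=O)OC)c(OC)c1 | intermediate
14 | 3-methoxy-4-(methoxycarbonyl)-5-propylphenyl 2,4-dihydroxy-6-propylbenzoate | CCCc1cc(O)cc(O)c1C(=O)Oc1cc(CCC)c(C(=O)OC)c(OC)c1 | target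

**Step count**
Total steps: 7. Longest linear sequence: 5 (steps 1, 2, 3, 6, 7); the ring A branch (steps 4, 5) joins at step 6.

**Steps most likely to fail**

Step 6. Transmetalation from boron to copper may be slow, so that protodeboronation, oxidative homocoupling or hydroxylation of the boronic acid outpaces C–O reductive elimination; acid set free in the mixture may also trigger protodecarboxylation of the electron-rich acid. Fallback: the polarity is reversed to acyl transfer. Setting out from 7, the C–B bond is oxidised with aqueous H2O2 and NaHCO3 in THF at 0 °C to rt to give methyl 4-hydroxy-2-methoxy-6-propylbenzoate F1. Acid 12 is activated with trifluoroacetic anhydride in toluene at rt as 2,4-bis(benzyloxy)-6-propylbenzoic trifluoroacetic anhydride F2, an acylium-type donor that tolerates two ortho substituents. F2 then acylates the phenol F1, and the route is rejoined at 13.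

Step 1. The benzylic anion may add to the ester of unreacted 1 (Claisen-type self-condensation), or the product may be deprotonated and ethylated a second time. Fallback: the chain is extended from an electrophilic benzylic carbon instead. Setting out from 1, Wohl–Ziegler bromination (N-bromosuccinimide, AIBN, PhCF3, 80 °C) gives methyl 2-(bromomethyl)-6-methoxybenzoate F3. Coupling of F3 with EtMgBr under Li2CuCl4 catalysis in THF at −78 → 0 °C, where the shielded ester should not be attacked, returns to the route at 4.

Step 5. Hydroxide attack at the shielded carbonyl carbon may stall, and forcing conditions or warm acidification may cause loss of CO2 from the product. Fallback: the ester is cleaved at the unhindered O-methyl carbon instead of at the carbonyl. Setting out from 10, SN2 demethylation with LiI in pyridine at reflux gives lithium 2,4-bis(benzyloxy)-6-propylbenzoate F4, which on cold acidification with dilute HCl rejoins the route at 12.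

**Further compounds**
F1 | step 6 | methyl 4-hydroxy-2-methoxy-6-propylbenzoate | CCCc1cc(O)cc(OC)c1C(=O)OC
F2 | step 6 | 2,4-bis(benzyloxy)-6-propylbenzoic trifluoroacetic anhydride | CCCc1cc(OCc2ccccc2)cc(OCc2ccccc2)c1C(=O)OC(=O)C(F)(F)F
F3 | step 1 | methyl 2-(bromomethyl)-6-methoxybenzoate | COC(=O)c1c(CBr)cccc1OC
F4 | step 5 | lithium 2,4-bis(benzyloxy)-6-propylbenzoate | CCCc1cc(OCc2ccccc2)cc(OCc2ccccc2)c1C(=O)[O-].[Li+]
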